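**Retrosynthetic overview**
1. Target ⇐ benzyl-protected flavan–flavan-3-ol by global hydrogenolysis. The upper ring C is the last ring closed, by reductive etherification of the ring-A phenol onto a C2 aryl ketone (gives 2,4-cis).
2. Key disconnection, interflavan C4–C8 bond: an enantioenriched β-boryl ketone (a homoenolate, d3, equivalent of a chalcone) is arylated by the 8-bromo lower unit in a stereospecific Suzuki–Miyaura coupling. The enone β-carbon and the aryl bromide carbon, both acceptor carbons, are joined, and C4 is set by the catalyst.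
3. β-Boryl ketone ⇐ chalcone (asymmetric Cu-catalysed conjugate borylation) ⇐ acetophenone + benzaldehyde.
4. Lower unit ⇐ C8 bromination ⇐ cis-flavan-3-ol (transfer hydrogenation with dynamic kinetic resolution) ⇐ flavan-3-one ⇐ 3-nitro-2H-chromene from an oxa-Michael/Henry annulation (nitronate as acyl-anion equivalent for C3).
5. Ring order: lower ring C (step 1) → interflavan bond (step 7) → upper ring C (step 8).

The target is read with the upper 2-aryl and 4-aryl groups cis.

Assumption: the four O-protected building blocks used as starting materials are bought as catalogue compounds (each is one alkylation or one Henry condensation away from a commodity phenol or aldehyde).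
Assumption: the catalyst antipode written in step 6 is the one expected to give the drawn configuration, that step being matched to an invertive step 7; if a measured sense is the opposite, the mirror-image catalyst is used and nothing else changes. In step 3 the ligand enantiomer is chosen to deliver the drawn configuration.

**Step 1**
Reactants: 1 2,4-bis(benzyloxy)-6-hydroxybenzaldehyde; 2 (E)-1-(benzyloxy)-4-(2-nitroethenyl)benzene
Product: 4 rac-5,7-bis(benzyloxy)-2-[4-(benzyloxy)phenyl]-3-nitro-2H-chromene, via nitroaldol adduct 3 (not isolated)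
Conditions: DABCO (0.5 equiv), MeCN, 70 °C
Reagents that add atoms: none
Why: Oxa-Michael addition of the phenoxide to the nitroalkene gives a nitronate that adds to the neighbouring aldehyde (intramolecular Henry reaction) and dehydrates, so the nitro-bearing carbon acts as an acyl-anion equivalent for C3 and is joined to the formyl carbon (two acceptor carbons); C2 forms racemic and is corrected in step 3.

**Step 2**
Reactants: 4 rac-5,7-bis(benzyloxy)-2-[4-(benzyloxy)phenyl]-3-nitro-2H-chromene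
Product: 6 rac-5,7-bis(benzyloxy)-2-[4-(benzyloxy)phenyl]chroman-3-one, via ketimine 5 (not isolated)
Conditions: Fe powder, AcOH–H2O (9:1), 80 °C, Ar
Reagents that add atoms: water, O
Why: Iron in acetic acid reduces the conjugated nitroalkene to the enamine/ketimine, which water hydrolyses to the ketone (reductive Nef reaction), unmasking the C3 carbonyl; C2 stays racemic.

**Step 3**
Reactants: 6 rac-5,7-bis(benzyloxy)-2-[4-(benzyloxy)phenyl]chroman-3-one
Product: 7 (2R,3R)-5,7-bis(benzyloxy)-2-[4-(benzyloxy)phenyl]chroman-3-ol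
Conditions: RuCl(p-cymene)(TsDPEN) (2 mol %, its enantiomer chosen for the (2R,3R)-alcohol), HCO2H–Et3N (1:2), DMF, 40 °C
Reagents that add atoms: none
Why: Proposed new method: the C2–H of this α-aryl α-aryloxy ketone is acidic enough for the amine to racemise it faster than reduction, and the chiral Ru hydride reduces only the (2R)-ketone with hydride entering anti to the 2-aryl group, giving the cis (2R,3R)-alcohol by dynamic kinetic resolution; the closest known type is Noyori–Ikariya transfer hydrogenation with dynamic kinetic resolution of α-aryl cyclic ketones such as 2-arylcycloalkanones and isoflavanones.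

**Step 4**
Reactants: 7 (2R,3R)-5,7-bis(benzyloxy)-2-[4-(benzyloxy)phenyl]chroman-3-ol
Product: 8 (2R,3R)-5,7-bis(benzyloxy)-2-[4-(benzyloxy)phenyl]-8-bromochroman-3-ol
Conditions: NBS (1.0 equiv), CH2Cl2, −78 → −20 °C
Reagents that add atoms: N-bromosuccinimide, O=C1CCC(=O)N1Br
Why: Electrophilic aromatic bromination goes to C8 of the 5,7-dialkoxy ring, the site established for NBS on benzyl-protected flavan-3-ols, and leaves both stereocentres untouched.

**Step 5**
Reactants: 9 1-[4-(benzyloxy)phenyl]ethan-1-one; 10 2,4-bis(methoxymethoxy)benzaldehyde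
Product: 11 (E)-1-[4-(benzyloxy)phenyl]-3-[2,4-bis(methoxymethoxy)phenyl]prop-2-en-1-one
Conditions: KOH, EtOH, rt
Reagents that add atoms: none
Why: Claisen–Schmidt aldol condensation gives the E-enone; MOM and benzyl ethers are stable to base.

**Step 6**
Reactants: 11 (E)-1-[4-(benzyloxy)phenyl]-3-[2,4-bis(methoxymethoxy)phenyl]prop-2-en-1-one
Product: 12 (3R)-1-[4-(benzyloxy)phenyl]-3-[2,4-bis(methoxymethoxy)phenyl]-3-(4,4,5,5-tetramethyl-1,3,2-dioxaborolan-2-yl)propan-1-one
Conditions: CuCl (5 mol %), (S)-1-[(R)-2-(diphenylphosphino)ferrocenyl]ethyldicyclohexylphosphine (6 mol %), NaOt-Bu (10 mol %), B2pin2 (1.1 equiv), MeOH (2 equiv), THF, rt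
Reagents that add atoms: bis(pinacolato)diboron, CC1(C)OB(OC1(C)C)B1OC(C)(C)C(C)(C)O1
Why: Copper-catalysed asymmetric conjugate borylation: the ligand-bound Cu–Bpin adds to one face of the enone β-carbon and methanol protonates the copper enolate, setting the C–B centre as (R) and turning the electrophilic β-carbon into a configurationally stable homoenolate (d3) equivalent.

**Step 7 (key step)**
Reactants: 8 (2R,3R)-5,7-bis(benzyloxy)-2-[4-(benzyloxy)phenyl]-8-bromochroman-3-ol; 12 (3R)-1-[4-(benzyloxy)phenyl]-3-[2,4-bis(methoxymethoxy)phenyl]-3-(4,4,5,5-tetramethyl-1,3,2-dioxaborolan-2-yl)propan-1-one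
Product: 13 (3S)-1-[4-(benzyloxy)phenyl]-3-[2,4-bis(methoxymethoxy)phenyl]-3-[(2R,3R)-5,7-bis(benzyloxy)-2-[4-(benzyloxy)phenyl]-3-hydroxychroman-8-yl]propan-1-one
Conditions: Pd(OAc)2 (10 mol %), XPhos (20 mol %), K2CO3 (3 equiv), toluene–H2O (10:1), 90 °C
Reagents that add atoms: none
Why: Proposed new method: the hindered aryl bromide adds oxidatively to zerovalent palladium, the secondary benzylic boronate then transmetalates with the ketone oxygen coordinated to boron so that carbon is transferred from the back side (inversion, (R)-C–B to (S)-C–aryl), and reductive elimination must outrun β-hydride elimination; this homoenolate arylation joins the enone β-carbon to the aryl bromide carbon, and its closest known type is the stereospecific Suzuki–Miyaura coupling of enantioenriched secondary benzylic and β-carbonyl alkylboron reagents.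

**Step 8**
Reactants: 13 (3S)-1-[4-(benzyloxy)phenyl]-3-[2,4-bis(methoxymethoxy)phenyl]-3-[(2R,3R)-5,7-bis(benzyloxy)-2-[4-(benzyloxy)phenyl]-3-hydroxychroman-8-yl]propan-1-one
Product: 16 (2S,4S)-2-[4-(benzyloxy)phenyl]-4-[(2R,3R)-5,7-bis(benzyloxy)-2-[4-(benzyloxy)phenyl]-3-hydroxychroman-8-yl]chroman-7-ol, via keto-diphenol 14 (not isolated), via cyclic hemiketal 15 (not isolated)
Conditions: HCl (1 M), MeOH–THF, 40 °C; concentrate; then Et3SiH (3 equiv), TFA, CH2Cl2, −20 °C
Reagents that add atoms: none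
Why: Acidic methanol removes both MOM acetals, the freed ortho-phenol of ring A (the only free phenol ortho to C4, since O7 of ring D stays benzylated) closes on the aryl ketone to the cyclic hemiketal, and Et3SiH reduces the derived 2-aryl oxocarbenium ion with hydride entering anti to the C4 aryl group, placing the 2-aryl group cis to it (2S); reductive etherification by ionic hydrogenation.

**Step 9**
Reactants: 16 (2S,4S)-2-[4-(benzyloxy)phenyl]-4-[(2R,3R)-5,7-bis(benzyloxy)-2-[4-(benzyloxy)phenyl]-3-hydroxychroman-8-yl]chroman-7-ol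
Product: 17 (2R,3R)-8-[(2S,4S)-7-hydroxy-2-(4-hydroxyphenyl)chroman-4-yl]-2-(4-hydroxyphenyl)chromane-3,5,7-triol
Conditions: H2 (1 atm), Pd(OH)2/C, THF–MeOH, rt
Reagents that add atoms: none
Why: Hydrogenolysis of the four benzyl ethers; the benzylic ring C–O bonds of both flavan units survive these conditions, as in benzyl-protected proanthocyanidin syntheses, and no stereocentre is touched.

**Compound list**
1 | 2,4-bis(benzyloxy)-6-hydroxybenzaldehyde | O=Cc1c(O)cc(OCc2ccccc2)cc1OCc1ccccc1 | starting material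
2 | (E)-1-(benzyloxy)-4-(2-nitroethenyl)benzene | [O-][N+](=O)/C=C/c1ccc(OCc2ccccc2)cc1 | starting material
3 | nitroaldol adduct: rac-5,7-bis(benzyloxy)-2-[4-(benzyloxy)phenyl]-3-nitrochroman-4-ol (diastereomer mixture) | OC1c2c(OCc3ccccc3)cc(OCc3ccccc3)cc2OC(c2ccc(OCc3ccccc3)cc2)C1[N+](=O)[O-] | intermediate
4 | rac-5,7-bis(benzyloxy)-2-[4-(benzyloxy)phenyl]-3-nitro-2H-chromene | [O-][N+](=O)C1=Cc2c(OCc3ccccc3)cc(OCc3ccccc3)cc2OC1c1ccc(OCc2ccccc2)cc1 | intermediate
5 | ketimine: rac-5,7-bis(benzyloxy)-2-[4-(benzyloxy)phenyl]chroman-3-imine | N=C1Cc2c(OCc3ccccc3)cc(OCc3ccccc3)cc2OC1c1ccc(OCc2ccccc2)cc1 | intermediate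
6 | rac-5,7-bis(benzyloxy)-2-[4-(benzyloxy)phenyl]chroman-3-one | O=C1Cc2c(OCc3ccccc3)cc(OCc3ccccc3)cc2OC1c1ccc(OCc2ccccc2)cc1 | intermediate
7 | (2R,3R)-5,7-bis(benzyloxy)-2-[4-(benzyloxy)phenyl]chroman-3-ol (5,7,4'-tri-O-benzyl-epiafzelechin) | O[C@@H]1Cc2c(OCc3ccccc3)cc(OCc3ccccc3)cc2O[C@@H]1c1ccc(OCc2ccccc2)cc1 | intermediate
8 | (2R,3R)-5,7-bis(benzyloxy)-2-[4-(benzyloxy)phenyl]-8-bromochroman-3-ol | O[C@@H]1Cc2c(OCc3ccccc3)cc(OCc3ccccc3)c(Br)c2O[C@@H]1c1ccc(OCc2ccccc2)cc1 | intermediate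
9 | 1-[4-(benzyloxy)phenyl]ethan-1-one | CC(=O)c1ccc(OCc2ccccc2)cc1 | starting material
10 | 2,4-bis(methoxymethoxy)benzaldehyde | COCOc1ccc(C=O)c(OCOC)c1 | starting material
11 | (E)-1-[4-(benzyloxy)phenyl]-3-[2,4-bis(methoxymethoxy)phenyl]prop-2-en-1-one | COCOc1ccc(/C=C/C(=O)c2ccc(OCc3ccccc3)cc2)c(OCOC)c1 | intermediate
12 | (3R)-1-[4-(benzyloxy)phenyl]-3-[2,4-bis(methoxymethoxy)phenyl]-3-(4,4,5,5-tetramethyl-1,3,2-dioxaborolan-2-yl)propan-1-one | O=C(c1ccc(OCc2ccccc2)cc1)C[C@@H](B1OC(C)(C)C(C)(C)O1)c1ccc(OCOC)cc1OCOC | intermediate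
13 | (3S)-1-[4-(benzyloxy)phenyl]-3-[2,4-bis(methoxymethoxy)phenyl]-3-[(2R,3R)-5,7-bis(benzyloxy)-2-[4-(benzyloxy)phenyl]-3-hydroxychroman-8-yl]propan-1-one | O=C(c1ccc(OCc2ccccc2)cc1)C[C@H](c1c(OCc2ccccc2)cc(OCc2ccccc2)c2c1O[C@H](c1ccc(OCc3ccccc3)cc1)[C@H](O)C2)c1ccc(OCOC)cc1OCOC | intermediate
14 | keto-diphenol: (3S)-1-[4-(benzyloxy)phenyl]-3-(2,4-dihydroxyphenyl)-3-[(2R,3R)-5,7-bis(benzyloxy)-2-[4-(benzyloxy)phenyl]-3-hydroxychroman-8-yl]propan-1-one | O=C(c1ccc(OCc2ccccc2)cc1)C[C@H](c1c(OCc2ccccc2)cc(OCc2ccccc2)c2c1O[C@H](c1ccc(OCc3ccccc3)cc1)[C@H](O)C2)c1ccc(O)cc1O | intermediate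
15 | cyclic hemiketal: (4S)-2-[4-(benzyloxy)phenyl]-4-[(2R,3R)-5,7-bis(benzyloxy)-2-[4-(benzyloxy)phenyl]-3-hydroxychroman-8-yl]chromane-2,7-diol (C2 epimers) | OC1(c2ccc(OCc3ccccc3)cc2)C[C@H](c2c(OCc3ccccc3)cc(OCc3ccccc3)c3c2O[C@H](c2ccc(OCc4ccccc4)cc2)[C@H](O)C3)c2ccc(O)cc2O1 | intermediate
16 | (2S,4S)-2-[4-(benzyloxy)phenyl]-4-[(2R,3R)-5,7-bis(benzyloxy)-2-[4-(benzyloxy)phenyl]-3-hydroxychroman-8-yl]chroman-7-ol | C(c1ccccc1)Oc1ccc([C@@H]2C[C@H](c3c(OCc5ccccc5)cc(OCc5ccccc5)c4c3O[C@H](c3ccc(OCc5ccccc5)cc3)[C@H](O)C4)c3ccc(O)cc3O2)cc1 | intermediate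
17 | (2R,3R)-8-[(2S,4S)-7-hydroxy-2-(4-hydroxyphenyl)chroman-4-yl]-2-(4-hydroxyphenyl)chromane-3,5,7-triol | Oc1ccc([C@@H]2C[C@H](c3c(O)cc(O)c4c3O[C@H](c3ccc(O)cc3)[C@H](O)C4)c3ccc(O)cc3O2)cc1 | target

**Step count and risks**
Total steps: 9. Longest linear sequence: 7 (steps 1, 2, 3, 4, 7, 8, 9).

Most likely to fail, first: step 7. The coupling joins a secondary benzylic boronate to an aryl bromide flanked by two ortho oxygens. Likely losses are β-hydride elimination back to 11, protodeboronation, and an incomplete or unexpected stereochemical course. The fallback gives up the boron chemistry and uses normal polarity; it sets out from 11 (with 7 as partner, so steps 4 and 6 are dropped) and comes back at 16. HCl in MeOH–AcOH cleaves the MOM groups of 11 and cyclises the resulting 2-hydroxychalcone to 2-[4-(benzyloxy)phenyl]-7-hydroxychromenylium chloride F1. Compound 7 then adds through C8 to C4 of F1 (MeCN–AcOH, rt) to give (4S)-2-[4-(benzyloxy)phenyl]-4-[(2R,3R)-5,7-bis(benzyloxy)-2-[4-(benzyloxy)phenyl]-3-hydroxychroman-8-yl]-4H-chromen-7-ol F2 together with its (4R) epimer F3, which are separated on silica. Et3SiH/TFA at −20 °C protonates F2 to the same oxocarbenium ion as in step 8 and reduces it to 16.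

Second: step 3. Racemisation of C2 may be too slow, or the catalyst may discriminate the two flanking sp3 carbons poorly. The fallback replaces the dynamic resolution by diastereoselective reduction and enzymatic resolution; it sets out from 6 and comes back at 7. LiBH(s-Bu)3 (THF, −78 °C) adds hydride anti to the 2-aryl group to give rac-cis-5,7-bis(benzyloxy)-2-[4-(benzyloxy)phenyl]chroman-3-ol F4. A hydrolase screened for this sense (vinyl acetate, t-BuOMe, 35 °C) then acetylates the (2S,3S) enantiomer to (2S,3S)-5,7-bis(benzyloxy)-2-[4-(benzyloxy)phenyl]chroman-3-yl acetate F5 and leaves (2R,3R)-7 (at most 50 %).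

Third: step 2. The dissolving-metal reduction may over-reduce to the amine or give enol-derived by-products. The fallback separates reduction and carbonyl unmasking; it sets out from 4 and comes back at 6. NaBH4 (THF–EtOH, 0 °C) reduces the conjugated C=C to rac-5,7-bis(benzyloxy)-2-[4-(benzyloxy)phenyl]-3-nitrochromane F6. Its nitronate (NaOMe, MeOH) is then converted to 6 with aqueous TiCl3 buffered with NH4OAc (Nef reaction).

**Further compounds**
F1 | step 7 | 2-[4-(benzyloxy)phenyl]-7-hydroxychromenylium chloride | [Cl-].Oc1ccc2ccc(-c3ccc(OCc4ccccc4)cc3)[o+]c2c1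
F2 | step 7 | (4S)-2-[4-(benzyloxy)phenyl]-4-[(2R,3R)-5,7-bis(benzyloxy)-2-[4-(benzyloxy)phenyl]-3-hydroxychroman-8-yl]-4H-chromen-7-ol | C1(c2ccc(OCc3ccccc3)cc2)=C[C@H](c2c(OCc3ccccc3)cc(OCc3ccccc3)c3c2O[C@H](c2ccc(OCc4ccccc4)cc2)[C@H](O)C3)c2ccc(O)cc2O1
F3 | step 7 | (4R)-2-[4-(benzyloxy)phenyl]-4-[(2R,3R)-5,7-bis(benzyloxy)-2-[4-(benzyloxy)phenyl]-3-hydroxychroman-8-yl]-4H-chromen-7-ol | C1(c2ccc(OCc3ccccc3)cc2)=C[C@@H](c2c(OCc3ccccc3)cc(OCc3ccccc3)c3c2O[C@H](c2ccc(OCc4ccccc4)cc2)[C@H](O)C3)c2ccc(O)cc2O1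
F4 | step 3 | rac-cis-5,7-bis(benzyloxy)-2-[4-(benzyloxy)phenyl]chroman-3-ol (both enantiomers) | O[C@@H]1Cc2c(OCc3ccccc3)cc(OCc3ccccc3)cc2O[C@@H]1c1ccc(OCc2ccccc2)cc1.O[C@H]1Cc2c(OCc3ccccc3)cc(OCc3ccccc3)cc2O[C@H]1c1ccc(OCc2ccccc2)cc1
F5 | step 3 | (2S,3S)-5,7-bis(benzyloxy)-2-[4-(benzyloxy)phenyl]chroman-3-yl acetate | CC(=O)O[C@H]1Cc2c(OCc3ccccc3)cc(OCc3ccccc3)cc2O[C@H]1c1ccc(OCc2ccccc2)cc1
F6 | step 2 | rac-5,7-bis(benzyloxy)-2-[4-(benzyloxy)phenyl]-3-nitrochromane (diastereomer mixture) | [O-][N+](=O)C1Cc2c(OCc3ccccc3)cc(OCc3ccccc3)cc2OC1c1ccc(OCc2ccccc2)cc1
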